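**Retrosynthetic overview**
- The target, 3-nonadecylcyclohex-2-en-1-one, comes from its 4-ethoxycarbonyl derivative (a Hagemann-type ester) by ester hydrolysis and decarboxylation in the last step.
- The only ring is closed in the second-to-last step by intramolecular aldol condensation of a 1,5-diketone (ring bond C2–C3).
- The key C–C bond (ring bond C4–C5) comes from an intermolecular Michael addition of ethyl 3-oxodocosanoate to methyl vinyl ketone.
- The β-keto ester comes from icosanoic acid and Meldrum's acid (C-acylation, then ethanolysis).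

Assumption: the target has no stereocentre, so it is made as the one achiral compound drawn; stereocentres in intermediates are racemic and are erased before the end.

**Step 1**
Reactants: 1 icosanoic acid
Product: 2 icosanoyl chloride
Conditions: (COCl)2 (1.3 equiv), DMF (cat.), CH2Cl2, 0 °C to rt; concentrate, use crude
Reagents that add atoms: oxalyl chloride, O=C(Cl)C(=O)Cl
Why: Acid chloride formation through the DMF-derived chloroiminium (Vilsmeier-type) species; the saturated chain offers no competing site and the by-products are gases.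

**Step 2**
Reactants: 2 icosanoyl chloride; 3 Meldrum's acid (2,2-dimethyl-1,3-dioxane-4,6-dione)
Product: 4 5-(1-hydroxyicosylidene)-2,2-dimethyl-1,3-dioxane-4,6-dione
Conditions: pyridine (2.1 equiv), CH2Cl2, 0 °C to rt; wash with cold 1 M HCl, use crude
Reagents that add atoms: none
Why: Claisen-type C-acylation of the very acidic Meldrum's acid (pKa about 5) by the acid chloride gives the enolised acyl derivative cleanly, without O-acylation or double acylation.

**Step 3**
Reactants: 4 5-(1-hydroxyicosylidene)-2,2-dimethyl-1,3-dioxane-4,6-dione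
Product: 6 ethyl 3-oxodocosanoate, via icosanoylketene 5 (not isolated)
Conditions: anhydrous EtOH, reflux, 4 h; recrystallise
Reagents that add atoms: ethanol, CCO
Why: Thermal cycloreversion of the acyl Meldrum's acid loses acetone and CO2 to give an acylketene that ethanol traps (Oikawa–Yonemitsu β-keto ester synthesis).

**Step 4**
Reactants: 6 ethyl 3-oxodocosanoate; 7 methyl vinyl ketone (but-3-en-2-one)
Product: 8 rac-ethyl 2-icosanoyl-5-oxohexanoate
Conditions: NaOEt (5 mol%), EtOH/THF, 7 (1.1 equiv, slow addition), 0 °C to rt; then AcOH quench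
Reagents that add atoms: none
Why: Intermolecular Michael addition of the soft β-keto ester enolate to the unhindered enone forms the key C–C bond (ring C4–C5 of the target) at the doubly activated carbon only; the new stereocentre is racemic and is erased in step 6.

**Step 5**
Reactants: 8 rac-ethyl 2-icosanoyl-5-oxohexanoate
Product: 10 rac-ethyl 2-nonadecyl-4-oxocyclohex-2-ene-1-carboxylate, via ethyl 2-hydroxy-2-nonadecyl-4-oxocyclohexane-1-carboxylate 9 (not isolated)
Conditions: pyrrolidine (0.3 equiv), AcOH (0.3 equiv), toluene, reflux, Dean–Stark; dilute HCl wash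
Reagents that add atoms: none
Why: Intramolecular aldol condensation (the ring-closing half of a Robinson annulation, as in the Hagemann ester synthesis): the methyl-ketone enamine/enol attacks the long-chain ketone to close the six-membered ring, and azeotropic removal of water drives dehydration to the conjugated enone.

**Step 6**
Reactants: 10 rac-ethyl 2-nonadecyl-4-oxocyclohex-2-ene-1-carboxylate
Product: 12 3-nonadecylcyclohex-2-en-1-one, via 2-nonadecyl-4-oxocyclohex-2-ene-1-carboxylic acid 11 (not isolated)
Conditions: KOH (4 equiv), EtOH/THF/H2O, reflux; then 3 M HCl to pH 1, 60 °C; recrystallise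
Reagents that add atoms: none
Why: Saponification gives a vinylogous β-keto acid that loses CO2 through its dienol on acidification and warming, then tautomerises to the thermodynamically preferred conjugated 2-enone; the last stereocentre disappears here.

**Compound list**
1 | icosanoic acid (arachidic acid) | CCCCCCCCCCCCCCCCCCCC(=O)O | starting material
2 | icosanoyl chloride | CCCCCCCCCCCCCCCCCCCC(=O)Cl | intermediate
3 | Meldrum's acid (2,2-dimethyl-1,3-dioxane-4,6-dione) | CC1(C)OC(=O)CC(=O)O1 | starting material
4 | 5-(1-hydroxyicosylidene)-2,2-dimethyl-1,3-dioxane-4,6-dione | CCCCCCCCCCCCCCCCCCCC(O)=C1C(=O)OC(C)(C)OC1=O | intermediate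
5 | icosanoylketene (3-oxodocos-1-en-1-one) | CCCCCCCCCCCCCCCCCCCC(=O)C=C=O | intermediate
6 | ethyl 3-oxodocosanoate | CCCCCCCCCCCCCCCCCCCC(=O)CC(=O)OCC | intermediate
7 | methyl vinyl ketone (but-3-en-2-one) | CC(=O)C=C | starting material
8 | rac-ethyl 2-icosanoyl-5-oxohexanoate | CCCCCCCCCCCCCCCCCCCC(=O)C(CCC(C)=O)C(=O)OCC | intermediate
9 | ethyl 2-hydroxy-2-nonadecyl-4-oxocyclohexane-1-carboxylate (racemic, mixture of diastereomers) | CCCCCCCCCCCCCCCCCCCC1(O)CC(=O)CCC1C(=O)OCC | intermediate
10 | rac-ethyl 2-nonadecyl-4-oxocyclohex-2-ene-1-carboxylate | CCCCCCCCCCCCCCCCCCCC1=CC(=O)CCC1C(=O)OCC | intermediate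
11 | rac-2-nonadecyl-4-oxocyclohex-2-ene-1-carboxylic acid | CCCCCCCCCCCCCCCCCCCC1=CC(=O)CCC1C(=O)O | intermediate
12 | 3-nonadecylcyclohex-2-en-1-one (achiral) | CCCCCCCCCCCCCCCCCCCC1=CC(=O)CCC1 | target

**Totals**
Total step count: 6. Longest linear sequence: 6 steps (1 to 12).

**Steps most likely to fail, with fallbacks**

Step 4 (Michael addition). Risks are polymerisation of 7, a second Michael addition to 8, and slow reaction of the waxy β-keto ester. Fallback: starting from 6, replace the conjugate addition by an SN2 alkylation with a masked 3-oxobutyl electrophile. Alkylation of 6 with 2-(2-bromoethyl)-2-methyl-1,3-dioxolane (K2CO3, NaI (cat.), DMF, 60 °C) gives rac-ethyl 2-[2-(2-methyl-1,3-dioxolan-2-yl)ethyl]-3-oxodocosanoate F1. Ketal hydrolysis (1 M HCl, THF, rt) then returns to the route at 8.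

Step 5 (aldol cyclisation). Risks are the competing aldol mode, in which the chain α-methylene attacks the methyl ketone, and stalling at the ketol or at a β-enamino ester. Fallback: starting from 6, use an acceptor whose nucleophilic carbon is doubly activated, so the ring closure can go only one way. Michael addition of 6 to freshly prepared ethyl 3-oxopent-4-enoate (Nazarov reagent; Cs2CO3 (cat.), THF, 0 °C) gives rac-diethyl 2-icosanoyl-5-oxoheptanedioate F2. Knoevenagel-type ring closure of its active methylene onto the long-chain ketone (piperidine/AcOH (cat.), toluene, Dean–Stark) gives rac-diethyl 2-nonadecyl-4-oxocyclohex-2-ene-1,3-dicarboxylate F3. Saponification (KOH, aqueous EtOH, reflux; then HCl) gives 2-nonadecyl-4-oxocyclohex-2-ene-1,3-dicarboxylic acid F4. Its β-keto acid carboxyl is lost on warming, so the sequence comes back to the route at 11 (not isolated), which decarboxylates to 12 as in step 6.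

Step 6 (hydrolysis and decarboxylation). Risks are slow saponification of the hindered, lipophilic ester and base-induced retro-aldol or self-condensation of the enone. Fallback: starting from 4, carry an acid-labile ester so that no alkaline step is needed. Heating 4 with tert-butanol (3 equiv, toluene, reflux) gives tert-butyl 3-oxodocosanoate F5. Michael addition to 7 as in step 4 (KOtBu (5 mol%), t-BuOH/THF) gives rac-tert-butyl 2-icosanoyl-5-oxohexanoate F6. Cyclisation as in step 5 gives rac-tert-butyl 2-nonadecyl-4-oxocyclohex-2-ene-1-carboxylate F7. TsOH·H2O (cat.) in refluxing toluene cleaves the ester with loss of isobutene, coming back to the route at 11 (not isolated), which decarboxylates in the same flask to 12.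

**Further compounds**
F1 | step 4 | rac-ethyl 2-[2-(2-methyl-1,3-dioxolan-2-yl)ethyl]-3-oxodocosanoate | CCCCCCCCCCCCCCCCCCCC(=O)C(CCC1(C)OCCO1)C(=O)OCC
F2 | step 5 | rac-diethyl 2-icosanoyl-5-oxoheptanedioate | CCCCCCCCCCCCCCCCCCCC(=O)C(CCC(=O)CC(=O)OCC)C(=O)OCC
F3 | step 5 | rac-diethyl 2-nonadecyl-4-oxocyclohex-2-ene-1,3-dicarboxylate | CCCCCCCCCCCCCCCCCCCC1=C(C(=O)OCC)C(=O)CCC1C(=O)OCC
F4 | step 5 | rac-2-nonadecyl-4-oxocyclohex-2-ene-1,3-dicarboxylic acid | CCCCCCCCCCCCCCCCCCCC1=C(C(=O)O)C(=O)CCC1C(=O)O
F5 | step 6 | tert-butyl 3-oxodocosanoate | CCCCCCCCCCCCCCCCCCCC(=O)CC(=O)OC(C)(C)C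
F6 | step 6 | rac-tert-butyl 2-icosanoyl-5-oxohexanoate | CCCCCCCCCCCCCCCCCCCC(=O)C(CCC(C)=O)C(=O)OC(C)(C)C
F7 | step 6 | rac-tert-butyl 2-nonadecyl-4-oxocyclohex-2-ene-1-carboxylate | CCCCCCCCCCCCCCCCCCCC1=CC(=O)CCC1C(=O)OC(C)(C)C
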